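| setting | north-west | south-west | south-east | eta | delta | alpha |
|---|---|---|---|---|---|---|
| starting material | 0.50 M | 0.50 M | 0.50 M | 0.50 M (fed, over 1.5 h) | 0.50 M | 0.50 M |
| second substrate | 0.50 M | 0.25 M | 1 M | 0.500 M | 0.500 M | 0.500 M (fed, over 1.5 h) |
| coupling partner | 0.65 M | 0.65 M | 0.65 M | 0.650 M | 0.650 M | 0.650 M |
| free catalyst | 5 mM | 5 mM | 5 mM | 5.0 mM | 5.0 mM | 5.0 mM |
| remark | run made earlier | run made earlier | run made earlier | all else is in the flask from the start; the feed brings no volume worth counting | everything together at the start | all else is in the flask from the start; the feed brings no volume worth counting |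
| time |  |  |  | 2.5 h | 2.5 h | 2.5 h |

- north-west (time / min: target / %, isomer of the product / %, starting material / %): 15.0: 9.6, 3.6, 88.2; 30.0: 10.1, 5.1, 84.5; 50.0: 9.5, 6.1, 85.5; 60.0: 10.8, 7.4, 85.4; 80.0: 7.8, 8.9, 85.1; 90.0: 7.9, 6.1, 84.6
- south-west (time / h: target / %, isomer of the product / %, starting material / %): 0.200: 11.8, 5.7, 82.1; 0.667: 14.0, 13.6, 74.6; 1.00: 11.9, 16.1, 72.1; 1.50: 11.0, 18.4, 70.7; 2.50: 10.7, 17.1, 71.7; 3.00: 11.8, 17.3, 71.7
- south-east (time / h: target / %, isomer of the product / %, starting material / %): 0.200: 6.2, 2.2, 93.8; 0.667: 6.6, 3.5, 90.9; 1.00: 6.0, 1.9, 90.1; 1.50: 5.3, 2.2, 91.6; 2.50: 6.9, 3.2, 92.7; 3.00: 4.1, 3.6, 93.1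

(standard deviation of a reading: 1 percentage point)

- the numbers in the tables scatter with a standard deviation of 1 percentage point

1. the flask with the highest share of target in target plus isomer of the product ("all alike" if they lie within 1.5 percentage points) (eta / delta / alpha / all alike)
2. share of target in target plus isomer of the product at the end, eta
3. share of target in target plus isomer of the product at the end, delta
4. share of target in target plus isomer of the product at the end, alpha

**Reading constants.** The constant these runs give us is read, not looked up: the stall product, which is the fraction of starting material converted at the last reading times c(second substrate) as charged, on average 0.0723 M. The north-west, south-west and south-east runs give 0.0770 M, 0.0707 M and 0.0690 M.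

**Start rates.** Up to the first reading, the south-west run converts 0.895 h⁻¹ of its charge, the north-west run 0.472 h⁻¹ and the south-east run 0.310 h⁻¹. So, as read, going from 0.25 M to 0.50 M of second substrate lowers this mean rate by a factor of 1.90, and going on to 1 M by 1.52 more. Then comes the second slowing. After its first reading, the north-west run converts 0.0288 h⁻¹, a factor of 16.4 down, though this reading is rough at this scatter.

**Our reckoning.** Summed up, the slowing leaves a stall: with the other charges as in these runs, we take final conversion as the stall product over c(second substrate). That gives 14.5 % for delta. For alpha, taking the feed as half the charge on average, it gives 28.9 %. The earlier runs held starting material at 0.50 M, so eta stays open, and this reckons conversion, not the share.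

**The forecast.** It expects delta highest, with 35 % for eta, 55 % for delta and 35 % for alpha, and reads the stall as “the catalyst dies, and it dies faster with more second substrate”.

**Flask result.** Eta holds the highest share, 50.2 %, against 47.4 % in delta and 39.6 % in alpha.

    2 coupling partner → self-condensation product (k = 0.00140 L mol⁻¹ s⁻¹)
    coupling partner + catalyst intermediate A → free catalyst + target (k = 0.400 L mol⁻¹ s⁻¹)
    coupling partner + catalyst intermediate B → free catalyst + second product (k = 0.180 L mol⁻¹ s⁻¹)
    starting material + free catalyst ⇌ catalyst intermediate A (K = 2.10 L mol⁻¹, k = 0.490 L mol⁻¹ s⁻¹)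
    target + free catalyst ⇌ isomer of the product + free catalyst, rate k5*[free catalyst]*[target] forward; the back reaction follows from the equilibrium constant (K = 1.70, k = 0.760 L mol⁻¹ s⁻¹)
    second substrate + free catalyst ⇌ catalyst intermediate B (K = 290 L mol⁻¹, k = 0.530 L mol⁻¹ s⁻¹)

**Stall product.** At 2.50 h, delta keeps 0.010 % of its coupling partner, the limiting reagent, while 97.2 % of its catalyst stands as catalyst intermediate B. Our stall product over delta's charge gave 14.5 %, and delta converted 16.1 %. Over half of alpha's charge it gave 28.9 %, and alpha converted 41.3 %.

All runs were generated by integration on assumed constants; scatter was added.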